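(The numbers in the tables are calculated with made-up constants.)

One point of substrate consumed is our unit: we follow that molecule past its forks and ask whether it still stands as target.

in all of them: gas phase 2.9 mM (held)
- west: substrate 0.059 M; the very flask that is asked about, followed so far
- east: substrate 0.040 M; run made earlier
- flask: substrate 0.059 M; time 4.0 min

- west (time / s: target / %, substrate / %): 15.0: 2.6, 96.4; 40.0: 7.5, 89.1; 80.0: 14.0, 77.7; 120: 16.5, 67.1
- east (time / s: target / %, substrate / %): 12.0: 2.2, 98.0; 30.0: 6.6, 92.5; 60.0: 11.9, 82.5; 90.0: 16.9, 75.6

(readings scatter by 0.5 percentage points)

1. how much target there is at 4.0 min, in percent of the substrate charged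
2. the change that raises the amount of target at 4.0 min, in percent of the substrate charged most ("none" if none brings more than 2 percentage points) (alpha / eta / none)
3. amount of target at 4.0 min, in percent of the substrate charged, after alpha

- alpha: doubling the saturation concentration of gas phase, all else as stated
- eta: doubling the transfer coefficient of the gas phase, all else as stated

- the numbers in the tables scatter with a standard deviation of 0.5 percentage points
- at the start none of the gas phase is in solution

The west run gives that chance as the share, target over substrate consumed (the integral selectivity): 68.8% at 40.0 s, 50.2% at 120 s. We carry the span, the consumption over which the share drops to 0.5 of itself: 48.2% of the charge. An exponential decay through the last west reading would leave 45.0% substrate at 4.0 min, so we reckon 20.1% target.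

Turned round: alpha would bring under 2 percentage points if doubled gas merely ran the clock twice as fast with the span unchanged. Substrate would be 20.3% and target 20.4%, a gain below the margin. That needs equal shares at equal consumption in both runs. East, at 24.4% consumed, shows 69.3%; the west curve there gives 56.7%. A reading's scatter puts about 2.05% on the east share, less than that gap, so we read part of the loss as following loading, not gas, and the west flask as standing well away from that outcome. If the loss did not depend on gas, the span would double and we reckon target at 36.2%; we take the middle, 28.3%, and choose alpha. In the west run the first 15.0 s consume 0.144 min⁻¹ of the charge, a little less than the 0.159 min⁻¹ between 80.0 s and 120 s, so we expect the gas to arrive quickly and eta to offer little.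

The forecast said 15.5%, and 17.5% after alpha (“Doubling saturation doubles dissolved gas”), below our 20.1% and 28.3%.

The flask gives 20.8%; alpha adds 6.3 points, eta 1.2 points, and alpha reaches 27.0%. At 4.00 min the flask holds 33.4% of the charge as side product, which counts twice in that percentage as it holds two units of substrate, and which forms from substrate and target without gas.

    gas phase ⇌ dissolved gas, rate k1*(csat - [dissolved gas]) (kL = 0.235 s⁻¹)
    substrate + dissolved gas → target (k = 1.17 M⁻¹ s⁻¹)
    dissolved gas + target → over-reacted product (k = 0.747 M⁻¹ s⁻¹)
    2 dissolved gas → homo dimer (k = 0.314 M⁻¹ s⁻¹)
    substrate + target → side product (k = 0.133 M⁻¹ s⁻¹)

With 40% substrate left, the span gives 20.4% target in this flask.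

The same flask read at 6.0 min has 23% substrate left, and the span gives 20.5% target; computed, it holds 20.8%.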